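**Retrosynthetic overview**
1. The target is 3,5,2',4'-tetrahydroxy-7,8,5'-trimethoxyflavone. On ring A, C5–OH and C8–OMe are para, and C8a (which carries O1) lies between C8 and C4a. Ring A is therefore the reduced, O-alkylated form of a 2-acyl-5-methoxy-1,4-benzoquinone whose free β-carbon is C8a.
2. Last disconnections: the benzyl ethers at O3, O2' and O4', and the O8 methyl group. The methyl goes on selectively because C5–OH is chelated to C4=O.
3. Key disconnection O1–C8a: ring C is the only ring built (rings A and B are purchased arenes). It closes when the enol oxygen of a 2-benzyloxy-1,3-diketone adds to the anodically generated acylquinone.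
4. The diketone comes from C-acylation (bond C2–C3) of the polyanion of a 2,5-dihydroxy-4-methoxyphenyl benzyloxymethyl ketone with the ring B acid chloride.
5. Ketone: methoxyhydroquinone (MOM protection, bromination, Br–Li exchange) plus the Weinreb amide of benzyloxyacetic acid. Ring B: isovanillin by Baeyer–Villiger, benzylation, Vilsmeier–Haack and Pinnick reactions.

Key step: step 13

Remark: the target has no stereocentre. Compound 20 is drawn as the diketo tautomer, although it should equilibrate with its chelated enol and with the cyclic 2-hydroxyflavanone hemiketal.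

**Step 1**
Reactants: 1 isovanillin
Product: 2 3-(benzyloxy)-4-methoxybenzaldehyde
Conditions: BnBr, K2CO3, DMF, rt
Reagents that add atoms: benzyl bromide BrCc1ccccc1
Why: Williamson etherification of the only phenol, with the aldehyde inert to carbonate and benzyl bromide.

**Step 2**
Reactants: 2 3-(benzyloxy)-4-methoxybenzaldehyde
Product: 4 3-(benzyloxy)-4-methoxyphenol, via aryl formate 3 (not isolated)
Conditions: mCPBA, CH2Cl2, 0 °C→rt; aq NaHCO3 wash, solvent swap; K2CO3 (cat.), MeOH, rt
Reagents that add atoms: mCPBA O=C(OO)c1cccc(Cl)c1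
Why: Baeyer–Villiger oxidation in which the aryl group, made electron-rich by the para methoxy group, migrates in preference to hydride, and catalytic methanolysis then frees the phenol from the formate.

**Step 3**
Reactants: 4 3-(benzyloxy)-4-methoxyphenol
Product: 5 2,4-bis(benzyloxy)-1-methoxybenzene
Conditions: BnBr, K2CO3, DMF, 50 °C
Reagents that add atoms: benzyl bromide BrCc1ccccc1
Why: Williamson etherification of the new phenol completes the oxygen pattern of ring B.

**Step 4**
Reactants: 5 2,4-bis(benzyloxy)-1-methoxybenzene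
Product: 7 2,4-bis(benzyloxy)-5-methoxybenzaldehyde, via iminium chloride 6 (not isolated)
Conditions: POCl3, DMF, 0→60 °C; then H2O, 0 °C→rt
Reagents that add atoms: DMF CN(C)C=O; water O
Why: Vilsmeier–Haack formylation should go to the one carbon that is ortho to one benzyloxy group and para to the other, because the carbon between the two benzyloxy groups is shielded and the carbon next to OMe is meta to both.

**Step 5**
Reactants: 7 2,4-bis(benzyloxy)-5-methoxybenzaldehyde
Product: 8 2,4-bis(benzyloxy)-5-methoxybenzoic acid
Conditions: NaClO2, NaH2PO4, 2-methyl-2-butene, t-BuOH/THF/H2O, rt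
Reagents that add atoms: sodium chlorite [Na+].[O-]Cl=O
Why: Pinnick oxidation converts the aldehyde to the acid under near-neutral conditions, and the alkene takes up HOCl before it can chlorinate the electron-rich ring.

**Step 6**
Reactants: 8 2,4-bis(benzyloxy)-5-methoxybenzoic acid
Product: 9 2,4-bis(benzyloxy)-5-methoxybenzoyl chloride
Conditions: (COCl)2, DMF (cat.), CH2Cl2, 0 °C→rt; evaporated and used crude
Reagents that add atoms: oxalyl chloride O=C(Cl)C(=O)Cl
Why: acid chloride formation through catalytic chloroiminium activation runs at room temperature without a Lewis acid, so the benzyl ethers stay in place.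

**Step 7**
Reactants: 10 benzyloxyacetic acid
Product: 12 2-(benzyloxy)-N-methoxy-N-methylacetamide, via acylimidazole 11 (not isolated)
Conditions: 1,1'-carbonyldiimidazole, CH2Cl2, rt; then MeNHOMe·HCl, rt
Reagents that add atoms: N,O-dimethylhydroxylamine hydrochloride CNOC.Cl
Why: amide formation through the acylimidazole gives the Weinreb amide without any reagent that could touch the benzyl ether.

**Step 8**
Reactants: 13 methoxyhydroquinone
Product: 14 2-methoxy-1,4-bis(methoxymethoxy)benzene
Conditions: MOMCl, iPr2NEt, CH2Cl2, 0 °C→rt, argon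
Reagents that add atoms: chloromethyl methyl ether COCCl
Why: O-alkylation of both phenols to acetals, chosen because a MOM ether ortho to a C–Li bond stabilises it by chelation whereas a silyl ether there would risk retro-Brook migration.

**Step 9**
Reactants: 14 2-methoxy-1,4-bis(methoxymethoxy)benzene
Product: 15 1-bromo-4-methoxy-2,5-bis(methoxymethoxy)benzene
Conditions: NBS, MeCN, 0 °C, dark
Reagents that add atoms: N-bromosuccinimide O=C1CCC(=O)N1Br
Why: electrophilic aromatic bromination should follow the orientation known for 1,2,4-trialkoxybenzenes and take the carbon para to OMe and ortho to a MOM ether, which is the future C4a.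

**Step 10**
Reactants: 15 1-bromo-4-methoxy-2,5-bis(methoxymethoxy)benzene; 12 2-(benzyloxy)-N-methoxy-N-methylacetamide
Product: 17 2-(benzyloxy)-1-[4-methoxy-2,5-bis(methoxymethoxy)phenyl]ethan-1-one, via aryllithium 16 (not isolated)
Conditions: n-BuLi, THF, −78 °C; then 12, −78→0 °C; aq NH4Cl
Reagents that add atoms: none
Why: bromine–lithium exchange followed by Weinreb ketone synthesis stops at the ketone through the chelated tetrahedral adduct, and it avoids a Friedel–Crafts acylation in which an alkoxyacetyl donor tends to decarbonylate and the benzyl ether would be exposed to a Lewis acid.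

**Step 11**
Reactants: 17 2-(benzyloxy)-1-[4-methoxy-2,5-bis(methoxymethoxy)phenyl]ethan-1-one
Product: 18 2-(benzyloxy)-1-(2,5-dihydroxy-4-methoxyphenyl)ethan-1-one
Conditions: conc. HCl (cat.), MeOH, 50 °C, argon
Reagents that add atoms: none
Why: acid-catalysed acetal exchange removes both MOM groups at the ketone stage, before any 1,3-diketone exists that acid could cyclodehydrate through the ortho hydroxyl.

**Step 12**
Reactants: 18 2-(benzyloxy)-1-(2,5-dihydroxy-4-methoxyphenyl)ethan-1-one; 9 2,4-bis(benzyloxy)-5-methoxybenzoyl chloride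
Product: 20 2-(benzyloxy)-1-[2,4-bis(benzyloxy)-5-methoxyphenyl]-3-(2,5-dihydroxy-4-methoxyphenyl)propane-1,3-dione, via trilithium enolate bisphenoxide 19 (not isolated)
Conditions: 18, LiN(SiMe3)2 (4.2 equiv), THF, −78→−10 °C, argon; then 9 in THF, −78 °C→rt; poured into ice-cold dilute HCl (to about pH 4); used promptly
Reagents that add atoms: none
Why: Claisen-type C-acylation of a polyhydroxyacetophenone polyanion, in which the enolate carbon is the most reactive site towards the aroyl chloride, any acyl group landing on the ortho phenoxide is carried to carbon by Baker–Venkataraman migration under the same base, the fourth equivalent of base holds the product as its enolate, and no deprotection is needed on the sensitive diketone.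

**Step 13**
Reactants: 20 2-(benzyloxy)-1-[2,4-bis(benzyloxy)-5-methoxyphenyl]-3-(2,5-dihydroxy-4-methoxyphenyl)propane-1,3-dione
Product: 23 3-(benzyloxy)-2-[2,4-bis(benzyloxy)-5-methoxyphenyl]-5,8-dihydroxy-7-methoxy-4H-chromen-4-one, via acylquinone 21 (not isolated), via flavone-5,8-quinone 22 (not isolated)
Conditions: divided cell (glass frit or Nafion), graphite-felt anode, Pt cathode, Ag/AgCl reference; 20 (about 5 mM) in MeCN/0.2 M aq NaOAc–AcOH buffer (pH about 6) 3:1, 0.1 M LiClO4, argon, 15 °C; potential held about 0.1 V past the first anodic peak located by cyclic voltammetry (expected well below +0.8 V) until the current falls to background (up to 4 F/mol); then aq Na2S2O4 added to the anolyte, rt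
Reagents that add atoms: none
Why: Proposed new method: two-electron, two-proton oxidation of the hydroquinone of 20 at carbon gives acylquinone 21, in which the only unsubstituted ring carbon next to the acyl-bearing carbon (the future C8a) is β both to the future C5 carbonyl and to the side-chain C4 carbonyl and is therefore the most electrophilic site of the molecule. Acetate-assisted enolisation of the now more acidic C3–H brings the enol oxygen on the ring B side within reach, its conjugate addition forms O1–C8a and closes ring C in a 6-endo-trig mode, and loss of the C8a proton restores the aromatic ring as 5,8-diol 23. The closest known reaction types are the anodic reactions in which electrogenerated quinones are trapped by 1,3-dicarbonyl enols and the oxa-Michael closure of 2-(2-hydroxybenzoyl)benzoquinones to xanthones, and what is new is a tethered enol oxygen as nucleophile leading to a 3-oxygenated chromone. Because 23 carries one more oxygen donor on ring A than 20, it is expected to be oxidised on at the same potential to quinone 22, a class of quinone that is isolable and is returned to the diol by Na2S2O4, hence the exhaustive electrolysis followed by reductive levelling. Chemoselectivity for ring A rests on the expected gap of several hundred millivolts between a hydroquinone and the acylated trialkoxybenzene ring B, the benzyl ethers or the enol, while site selectivity rests on geometry, since attack by C3 would need a four-membered ring and the only other six-membered option, 1,2-addition of the enol oxygen to the C5 carbonyl, is a reversible hemiketalisation with no path to an aromatic product. No stereocentre is formed, and the oxidation also removes the ortho hydroxyl (future C5–OH) as a nucleophile, which shuts off the classical cyclodehydration to the wrong 6-hydroxy-7-methoxyflavone.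

**Step 14**
Reactants: 23 3-(benzyloxy)-2-[2,4-bis(benzyloxy)-5-methoxyphenyl]-5,8-dihydroxy-7-methoxy-4H-chromen-4-one
Product: 24 3-(benzyloxy)-2-[2,4-bis(benzyloxy)-5-methoxyphenyl]-5-hydroxy-7,8-dimethoxy-4H-chromen-4-one
Conditions: MeI (1.1 equiv), K2CO3 (1.2 equiv), degassed acetone, argon, rt→40 °C
Reagents that add atoms: iodomethane CI
Why: chemoselective Williamson methylation, because the C5 hydroxyl is tied up in a strong hydrogen bond to C4=O and is ionised far less readily than the free C8 hydroxyl, the usual order of reactivity in 5-hydroxyflavones.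

**Step 15**
Reactants: 24 3-(benzyloxy)-2-[2,4-bis(benzyloxy)-5-methoxyphenyl]-5-hydroxy-7,8-dimethoxy-4H-chromen-4-one
Product: 25 2-(2,4-dihydroxy-5-methoxyphenyl)-3,5-dihydroxy-7,8-dimethoxy-4H-chromen-4-one (target)
Conditions: H2 (1 atm), 10% Pd/C, EtOAc/MeOH, rt
Reagents that add atoms: none
Why: catalytic hydrogenolysis cleaves the three benzyl ethers under neutral conditions that leave the methyl ethers and the tetrasubstituted C2=C3 bond of the pyrone untouched and exclude any acid-induced Wessely–Moser isomerisation.

**Compound list**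
1 | isovanillin | COc1ccc(C=O)cc1O | starting material
2 | 3-(benzyloxy)-4-methoxybenzaldehyde | COc1ccc(C=O)cc1OCc1ccccc1 | intermediate
3 | 3-(benzyloxy)-4-methoxyphenyl formate | COc1ccc(OC=O)cc1OCc1ccccc1 | intermediate
4 | 3-(benzyloxy)-4-methoxyphenol | COc1ccc(O)cc1OCc1ccccc1 | intermediate
5 | 2,4-bis(benzyloxy)-1-methoxybenzene | COc1ccc(OCc2ccccc2)cc1OCc1ccccc1 | intermediate
6 | [2,4-bis(benzyloxy)-5-methoxybenzylidene]dimethyliminium chloride | COc1cc(C=[N+](C)C)c(OCc2ccccc2)cc1OCc1ccccc1.[Cl-] | intermediate
7 | 2,4-bis(benzyloxy)-5-methoxybenzaldehyde | COc1cc(C=O)c(OCc2ccccc2)cc1OCc1ccccc1 | intermediate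
8 | 2,4-bis(benzyloxy)-5-methoxybenzoic acid | COc1cc(C(=O)O)c(OCc2ccccc2)cc1OCc1ccccc1 | intermediate
9 | 2,4-bis(benzyloxy)-5-methoxybenzoyl chloride | COc1cc(C(=O)Cl)c(OCc2ccccc2)cc1OCc1ccccc1 | intermediate
10 | benzyloxyacetic acid | O=C(O)COCc1ccccc1 | starting material
11 | 2-(benzyloxy)-1-(imidazol-1-yl)ethan-1-one | O=C(COCc1ccccc1)n1ccnc1 | intermediate
12 | 2-(benzyloxy)-N-methoxy-N-methylacetamide | CON(C)C(=O)COCc1ccccc1 | intermediate
13 | methoxyhydroquinone | COc1cc(O)ccc1O | starting material
14 | 2-methoxy-1,4-bis(methoxymethoxy)benzene | COc1cc(OCOC)ccc1OCOC | intermediate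
15 | 1-bromo-4-methoxy-2,5-bis(methoxymethoxy)benzene | COc1cc(OCOC)c(Br)cc1OCOC | intermediate
16 | [4-methoxy-2,5-bis(methoxymethoxy)phenyl]lithium | [Li]c1cc(OCOC)c(OC)cc1OCOC | intermediate
17 | 2-(benzyloxy)-1-[4-methoxy-2,5-bis(methoxymethoxy)phenyl]ethan-1-one | COc1cc(OCOC)c(C(=O)COCc2ccccc2)cc1OCOC | intermediate
18 | 2-(benzyloxy)-1-(2,5-dihydroxy-4-methoxyphenyl)ethan-1-one | COc1cc(O)c(C(=O)COCc2ccccc2)cc1O | intermediate
19 | trilithium enolate bisphenoxide of 18 | [Li+].[Li+].[Li+].COc1cc([O-])c(C([O-])=COCc2ccccc2)cc1[O-] | intermediate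
20 | 2-(benzyloxy)-1-[2,4-bis(benzyloxy)-5-methoxyphenyl]-3-(2,5-dihydroxy-4-methoxyphenyl)propane-1,3-dione | COc1cc(O)c(C(=O)C(OCc2ccccc2)C(=O)c2cc(OC)c(OCc3ccccc3)cc2OCc2ccccc2)cc1O | intermediate
21 | 2-{2-(benzyloxy)-3-[2,4-bis(benzyloxy)-5-methoxyphenyl]-3-oxopropanoyl}-5-methoxy-1,4-benzoquinone | COC1=CC(=O)C(C(=O)C(OCc2ccccc2)C(=O)c2cc(OC)c(OCc3ccccc3)cc2OCc2ccccc2)=CC1=O | intermediate
22 | 3-(benzyloxy)-2-[2,4-bis(benzyloxy)-5-methoxyphenyl]-7-methoxy-4H-chromene-4,5,8-trione | COC1=CC(=O)C2=C(OC(c3cc(OC)c(OCc4ccccc4)cc3OCc3ccccc3)=C(OCc3ccccc3)C2=O)C1=O | intermediate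
23 | 3-(benzyloxy)-2-[2,4-bis(benzyloxy)-5-methoxyphenyl]-5,8-dihydroxy-7-methoxy-4H-chromen-4-one | COc1cc(-c2oc3c(O)c(OC)cc(O)c3c(=O)c2OCc2ccccc2)c(OCc2ccccc2)cc1OCc1ccccc1 | intermediate
24 | 3-(benzyloxy)-2-[2,4-bis(benzyloxy)-5-methoxyphenyl]-5-hydroxy-7,8-dimethoxy-4H-chromen-4-one | COc1cc(-c2oc3c(OC)c(OC)cc(O)c3c(=O)c2OCc2ccccc2)c(OCc2ccccc2)cc1OCc1ccccc1 | intermediate
25 | 2-(2,4-dihydroxy-5-methoxyphenyl)-3,5-dihydroxy-7,8-dimethoxy-4H-chromen-4-one | COc1cc(-c2oc3c(OC)c(OC)cc(O)c3c(=O)c2O)c(O)cc1O | target

**Totals**
Total step count: 15.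
Longest linear sequence: 10 steps (steps 1–6, then 12–15).

**Steps most likely to fail**

**Step 13 (key step).**
- What may go wrong:
  - Enolisation of the 2-substituted diketone may be slow, so water or acetate may add to the quinone first.
  - The tricarbonyl chain may be cleaved hydrolytically.
  - Quinone–hydroquinone coupling may foul the anode.
- Fallback (known chemistry; sets out from Weinreb amide 12 and acid chloride 9, comes back at 23): ring C is closed by classical cyclodehydration on a phloroglucinol-type ring A, and the C8 oxygen is introduced afterwards, para to C5–OH, by Elbs persulfate oxidation. Purchased 5-methoxyresorcinol F1 is converted with MOMCl and iPr2NEt into 1-methoxy-3,5-bis(methoxymethoxy)benzene F2. This is lithiated between the two MOM ethers (n-BuLi, THF, 0 °C) and acylated with 12 to give 2-(benzyloxy)-1-[4-methoxy-2,6-bis(methoxymethoxy)phenyl]ethan-1-one F3. HCl in MeOH frees 2-(benzyloxy)-1-(2,6-dihydroxy-4-methoxyphenyl)ethan-1-one F4, whose two hydroxyls are equivalent. LiN(SiMe3)2 and 9 give 2-(benzyloxy)-1-[2,4-bis(benzyloxy)-5-methoxyphenyl]-3-(2,6-dihydroxy-4-methoxyphenyl)propane-1,3-dione F5. Catalytic TsOH in warm toluene dehydrates it to 3-(benzyloxy)-2-[2,4-bis(benzyloxy)-5-methoxyphenyl]-5-hydroxy-7-methoxy-4H-chromen-4-one F6. K2S2O8 in aqueous KOH/pyridine then gives the potassium flavon-8-yl sulfate F7, which warm dilute HCl hydrolyses to 23.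

**Step 12.**
- What may go wrong:
  - Acylation may occur at the remote O5 phenoxide instead of at carbon.
  - Poor solubility may leave polyanion formation incomplete.
  - Excess amide base may consume the acid chloride.
- Fallback (sets out from 18 and 9, comes back at 20): the intermolecular C-acylation is replaced by a stepwise Baker–Venkataraman sequence. Both phenols of 18 are esterified with two equivalents of 9 (pyridine, DMAP) to 2-[(benzyloxy)acetyl]-5-methoxy-1,4-phenylene bis[2,4-bis(benzyloxy)-5-methoxybenzoate] F8. KOt-Bu in THF moves the ortho aroyl group from oxygen to the α-carbon through a six-membered transition state, giving the 5-O-aroyl diketone F9. LiOH in aqueous THF at 0 °C under argon cleaves the remaining aryl ester, giving 20 and returning acid 8 for reuse.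

**Step 14.**
- What may go wrong:
  - Discrimination between the two hydroxyls may be lost, with alkylation at O5 as well.
  - The hydroquinone anion may be oxidised by air under base.
- Fallback (sets out from 23, comes back at 25): selectivity is moved from the alkylation to the dealkylation. Exhaustive methylation (Me2SO4, K2CO3, acetone, reflux, argon) gives 3-(benzyloxy)-2-[2,4-bis(benzyloxy)-5-methoxyphenyl]-5,7,8-trimethoxy-4H-chromen-4-one F10. BCl3 with pentamethylbenzene in CH2Cl2 (−78→0 °C) then removes the three benzyl groups. Through the boron chelate between O5 and C4=O it should also remove only the C5 methyl ether. This leads directly to 25 and makes step 15 unnecessary.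

**Further compounds**
F1 | step 13 | 5-methoxyresorcinol (purchased) | COc1cc(O)cc(O)c1
F2 | step 13 | 1-methoxy-3,5-bis(methoxymethoxy)benzene | COCOc1cc(OC)cc(OCOC)c1
F3 | step 13 | 2-(benzyloxy)-1-[4-methoxy-2,6-bis(methoxymethoxy)phenyl]ethan-1-one | COCOc1cc(OC)cc(OCOC)c1C(=O)COCc1ccccc1
F4 | step 13 | 2-(benzyloxy)-1-(2,6-dihydroxy-4-methoxyphenyl)ethan-1-one | COc1cc(O)c(C(=O)COCc2ccccc2)c(O)c1
F5 | step 13 | 2-(benzyloxy)-1-[2,4-bis(benzyloxy)-5-methoxyphenyl]-3-(2,6-dihydroxy-4-methoxyphenyl)propane-1,3-dione | COc1cc(O)c(C(=O)C(OCc2ccccc2)C(=O)c2cc(OC)c(OCc3ccccc3)cc2OCc2ccccc2)c(O)c1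
F6 | step 13 | 3-(benzyloxy)-2-[2,4-bis(benzyloxy)-5-methoxyphenyl]-5-hydroxy-7-methoxy-4H-chromen-4-one | COc1cc(O)c2c(=O)c(OCc3ccccc3)c(-c3cc(OC)c(OCc4ccccc4)cc3OCc3ccccc3)oc2c1
F7 | step 13 | potassium 3-(benzyloxy)-2-[2,4-bis(benzyloxy)-5-methoxyphenyl]-5-hydroxy-7-methoxy-4-oxo-4H-chromen-8-yl sulfate | COc1cc(O)c2c(=O)c(OCc3ccccc3)c(-c3cc(OC)c(OCc4ccccc4)cc3OCc3ccccc3)oc2c1OS(=O)(=O)[O-].[K+]
F8 | step 12 | 2-[(benzyloxy)acetyl]-5-methoxy-1,4-phenylene bis[2,4-bis(benzyloxy)-5-methoxybenzoate] | COc1cc(OC(=O)c2cc(OC)c(OCc3ccccc3)cc2OCc2ccccc2)c(C(=O)COCc2ccccc2)cc1OC(=O)c1cc(OC)c(OCc2ccccc2)cc1OCc1ccccc1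
F9 | step 12 | 5-{2-(benzyloxy)-3-[2,4-bis(benzyloxy)-5-methoxyphenyl]-3-oxopropanoyl}-4-hydroxy-2-methoxyphenyl 2,4-bis(benzyloxy)-5-methoxybenzoate | COc1cc(O)c(C(=O)C(OCc2ccccc2)C(=O)c2cc(OC)c(OCc3ccccc3)cc2OCc2ccccc2)cc1OC(=O)c1cc(OC)c(OCc2ccccc2)cc1OCc1ccccc1
F10 | step 14 | 3-(benzyloxy)-2-[2,4-bis(benzyloxy)-5-methoxyphenyl]-5,7,8-trimethoxy-4H-chromen-4-one | COc1cc(-c2oc3c(OC)c(OC)cc(OC)c3c(=O)c2OCc2ccccc2)c(OCc2ccccc2)cc1OCc1ccccc1
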